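At 4.0 h, the time of reading, the substrate that has reacted lies in two places, on the catalyst and in the product, so we reckon the two apart.

all flasks: substrate 1.1 M; free catalyst 5 mol%
- north-east: coupling partner 1.5 equiv; run made earlier
- south: coupling partner 2.4 equiv; run made earlier
- flask: coupling partner 1.10 equiv; time 4.0 h

| run | time / h | substrate / % | product / % |
|---|---|---|---|
| north-east | 1.00 | 94.1 | 2.1 |
| north-east | 2.00 | 91.4 | 3.5 |
| north-east | 3.00 | 89.3 | 6.7 |
| north-east | 4.00 | 86.9 | 8.1 |
| south | 1.00 | 93.4 | 2.3 |
| south | 2.00 | 90.6 | 5.1 |
| south | 3.00 | 87.5 | 7.5 |
| south | 4.00 | 85.5 | 10.9 |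

(readings scatter by 0.3 percentage points)

- part of the substrate that has reacted at 4.0 h
- share of the unused coupling partner that is free and not bound as idle adduct, at 4.0 h

- amounts and yields of by-product count idle adduct too
- steps under discussion: coupling partner + catalyst intermediate A <-> catalyst intermediate B; coupling partner + by-product <-> idle adduct; catalyst intermediate C -> free catalyst + product; substrate + free catalyst -> catalyst intermediate A; catalyst intermediate B <-> by-product + catalyst intermediate C
- the earlier runs do not show how much of coupling partner is bound; that part of a forecast is a guess

How much substrate does the catalyst hold? At 4.00 h the north-east run has lost more substrate than it has made product, by 5.00 % of the charge against a loading of 5 mol%, and the south run shows 3.60 %. This rough reading suggests a resting state in which each catalyst carries one substrate.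

How fast does the product leave? We take the turnover frequency, the product divided by the catalyst loading and the time: 0.405 h⁻¹ at 1.5 equiv and 0.545 h⁻¹ at 2.4 equiv. The two runs differ in c(coupling partner), and between them the apparent order in it reads 0.632.

What does that give at 1.10 equiv, below both runs? Extrapolated with that order, the turnover frequency comes to 0.333 h⁻¹, and the loading times one plus this frequency times the time gives 11.7 % reacted.

The forecast says 11.5 %, slightly below our figure, and guesses 95 % for the free share, having read “a weak, partly saturating dependence on coupling partner”.

The flask gives 11.8 % reacted, with 98.0 % of the unused coupling partner free.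

    coupling partner + catalyst intermediate A ⇌ catalyst intermediate B (K = 0.500 L mol⁻¹, k = 0.0440 L mol⁻¹ s⁻¹)
    coupling partner + by-product ⇌ idle adduct, settled at all times (K = 0.360 L mol⁻¹)
    catalyst intermediate C → free catalyst + product (k = 0.0150 s⁻¹)
    substrate + free catalyst → catalyst intermediate A (k = 0.00180 L mol⁻¹ s⁻¹)
    catalyst intermediate B ⇌ by-product + catalyst intermediate C (K = 5.70 M, k = 3.00 × 10⁻⁴ s⁻¹)

At 4.00 h the flask holds 60.7 % of its catalyst as catalyst intermediate A and 33.0 % as catalyst intermediate B, and its 7.05 % of product means a turnover frequency of 0.353 h⁻¹ against our 0.333 h⁻¹. The neighbour flask with 2 mol% of free catalyst reaches 0.361 h⁻¹; our frequency gives it 4.66 % reacted, and that flask stands at 4.78 %.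

(The earlier runs and the new flask were computed on assumed constants; the scatter is artificial.)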